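**Plan**

- Retrosynthesis: the CH2OH group at C4 is traced back to a methyl ester and the bromines at C2 and C6 to a late ortho-bromination of a phenol. The benzene ring is traced back to a cyclohexa-1,4-diene, which is cut at C2–C3 and C4–C5.
- Enabling feature: in the single benzene ring, C3 (Br) and C4 (CH2OH) are vicinal and C1 (OH) lies across the ring from C4. C3–C4 can therefore come from a 3-bromo-ynoate and C2–C1–C6–C5 from a butadiene oxygenated at its 2-position.
- Forward order: methyl propiolate is brominated at its terminus, and a Diels–Alder reaction with the 2-siloxydiene closes the only ring. DDQ then aromatizes and acid frees the phenol, Br2 fills both positions ortho to OH, and i-Bu2AlH reduces the ester.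
- Stereochemistry: the target is achiral and has no stereocentre, so only regiochemistry must be controlled, and the cycloaddition sets it.

Key step: step 2

Remark on the chemistry: the silyl dienol ether formed in the cycloaddition is assumed to be too easily hydrolysed for chromatography and is carried into the aromatization as the crude concentrate.

**Step 1**
Reactants: 1 methyl propiolate (methyl prop-2-ynoate); 2 N-bromosuccinimide
Product: 3 methyl 3-bromopropiolate (methyl 3-bromoprop-2-ynoate)
Conditions: NBS (1.1 equiv), AgNO3 (10 mol %), acetone, rt, dark
Reagents that add atoms: N-bromosuccinimide, O=C1CCC(=O)N1Br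
Why: Silver-catalysed electrophilic bromination of a terminal alkyne, in which AgNO3 converts the acidic propiolate C–H into a silver acetylide that takes Br+ from NBS, is the standard preparation of 1-bromoalkynes and leaves the ester untouched.

**Step 2**
Reactants: 3 methyl 3-bromopropiolate; 4 2-(trimethylsilyloxy)buta-1,3-diene (1.5 equiv)
Product: 5 methyl 2-bromo-4-[(trimethylsilyl)oxy]cyclohexa-1,4-diene-1-carboxylate
Conditions: toluene, BHT (cat.), 90 °C, sealed tube, N2; evaporate, use crude
Reagents that add atoms: none
Why: This is a thermal, concerted but asynchronous Diels–Alder reaction of normal electron demand between the HOMO of the electron-rich siloxydiene 4 and the LUMO of the electron-poor bromo-ynoate 3; the closest known reactions are the para-selective cycloadditions of 2-silyloxybutadienes with propiolate esters and the cycloadditions of 3-halopropiolates with dienes. The one six-membered carbocycle closes by intermolecular (4+2) cycloaddition, in which both new sigma bonds (C2–C3 and C4–C5 of the target) form in the same step. No stereocentre arises, because the alkyne supplies two sp2 carbons and both diene termini become CH2 groups. The selectivity required is regioselectivity: the largest HOMO coefficient of 4 sits on the CH2 attached to the siloxy-bearing carbon, and the largest LUMO coefficient of 3 sits on the brominated carbon, since the ester as acceptor and the bromine as lone-pair donor polarize the alkyne in the same direction. These two atoms therefore bond first, which places the siloxy carbon para to the ester carbon and meta to bromine. The alkyne dienophile delivers a 1,4-diene one oxidation level below the arene, and excess diene with a radical inhibitor should hold back oligomerization of the bromoalkyne.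

**Step 3**
Reactants: 5 methyl 2-bromo-4-[(trimethylsilyl)oxy]cyclohexa-1,4-diene-1-carboxylate
Product: 7 methyl 2-bromo-4-hydroxybenzoate, via silyl ether 6 (not isolated)
Conditions: DDQ (1.1 equiv), toluene, 0 °C to rt; filter; then 1 M HCl, THF, rt
Reagents that add atoms: none
Why: DDQ dehydrogenation of a cyclohexa-1,4-diene proceeds by hydride abstraction from a doubly allylic CH2 to a siloxy-stabilized cyclohexadienyl cation that loses a proton to give the arene, and the labile aryl trimethylsilyl ether is then hydrolysed by dilute acid, which leaves the methyl ester and the aryl bromide alone.

**Step 4**
Reactants: 7 methyl 2-bromo-4-hydroxybenzoate; 8 bromine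
Product: 10 methyl 2,3,5-tribromo-4-hydroxybenzoate, via dibromophenol 9 (not isolated)
Conditions: Br2 (2.2 equiv), AcOH, rt to 40 °C; Na2S2O3 (aq)
Reagents that add atoms: bromine, BrBr
Why: In this electrophilic aromatic bromination of a phenol the hydroxyl group activates only its two ortho positions, the para position being blocked by the ester, so bromine should enter first at the open C5 and then at the more hindered C3 between OH and Br, while the remaining C6–H is meta to OH and deactivated by the ester.

**Step 5**
Reactants: 10 methyl 2,3,5-tribromo-4-hydroxybenzoate
Product: 12 2,3,6-tribromo-4-(hydroxymethyl)phenol, via aldehyde 11 (not isolated)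
Conditions: i-Bu2AlH (3.5 equiv), CH2Cl2, −78 to 0 °C; KNaC4H4O6 (aq), then pH 5 buffer
Reagents that add atoms: none
Why: In this hydride reduction of an ester to a primary alcohol one equivalent of i-Bu2AlH is consumed by the phenol as an aluminium phenoxide and two more reduce the ester through the aldehyde, while aryl bromides are inert to this electrophilic hydride at low temperature and the mild, nearly neutral work-up avoids ionization of the 4-hydroxybenzyl alcohol.

**Compound list**

1 | methyl propiolate (methyl prop-2-ynoate) | C#CC(=O)OC | starting material
2 | N-bromosuccinimide | O=C1CCC(=O)N1Br | starting material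
3 | methyl 3-bromopropiolate (methyl 3-bromoprop-2-ynoate) | COC(=O)C#CBr | intermediate
4 | 2-(trimethylsilyloxy)buta-1,3-diene | C=CC(=C)O[Si](C)(C)C | starting material
5 | methyl 2-bromo-4-[(trimethylsilyl)oxy]cyclohexa-1,4-diene-1-carboxylate | COC(=O)C1=C(Br)CC(O[Si](C)(C)C)=CC1 | intermediate
6 | methyl 2-bromo-4-[(trimethylsilyl)oxy]benzoate | COC(=O)c1ccc(O[Si](C)(C)C)cc1Br | intermediate (not isolated)
7 | methyl 2-bromo-4-hydroxybenzoate | COC(=O)c1ccc(O)cc1Br | intermediate
8 | bromine | BrBr | starting material
9 | methyl 2,5-dibromo-4-hydroxybenzoate | COC(=O)c1cc(Br)c(O)cc1Br | intermediate (not isolated)
10 | methyl 2,3,5-tribromo-4-hydroxybenzoate | COC(=O)c1cc(Br)c(O)c(Br)c1Br | intermediate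
11 | 2,3,5-tribromo-4-hydroxybenzaldehyde | O=Cc1cc(Br)c(O)c(Br)c1Br | intermediate (not isolated)
12 | 2,3,6-tribromo-4-(hydroxymethyl)phenol | OCc1cc(Br)c(O)c(Br)c1Br | target

**Totals**

Total step count: 5. Longest linear sequence: 5 steps (1 → 3 → 5 → 7 → 10 → 12).

**Steps most likely to fail**

First, step 2. The cycloaddition may be too slow at a temperature the bromoalkyne tolerates, so that thermal oligomerization of 3, or dimerization and desilylation of 4, outruns ring formation; regiocontrol may also be incomplete. The fallback sets out from 3 and replaces the diene by the doubly activated, commercial (E)-1-methoxy-3-(trimethylsilyloxy)buta-1,3-diene (CO/C=C/C(=C)O[Si](C)(C)C). This diene should react at or near room temperature, and both of its donor groups direct its CH2 terminus to the brominated carbon. The same two ring bonds form and give racemic methyl 2-bromo-6-methoxy-4-[(trimethylsilyl)oxy]cyclohexa-1,4-diene-1-carboxylate F1. Because F1 is already at the oxidation level of the arene, dilute HCl in THF should hydrolyse the silyl enol ether and eliminate methanol from the resulting β-methoxy ketone. The dienone then tautomerizes to 7, where the route is rejoined and the DDQ step is no longer needed.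

Second, step 3. The silyl enol ether may hydrolyse before hydride is abstracted, and the freed β,γ-unsaturated ketone may isomerize into conjugation; the enol ether may also add to the quinone through carbon or oxygen. In either case dehydrogenation would stall. The fallback sets out from 5 and aromatizes by α-halogenation and dehydrohalogenation instead of hydride abstraction. Br2 (1.0 equiv) in CH2Cl2 at −78 °C should brominate the enol ether carbon with loss of bromotrimethylsilane and give racemic methyl 2,5-dibromo-4-oxocyclohex-1-ene-1-carboxylate F2. Et3N at 0 °C to rt then removes HBr by an E1cB pathway, and the cyclohexadienone tautomerizes to the phenol. After an acidic wash this is 7, where the route is rejoined.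

Third, step 5. The aluminium phenoxide formed first donates into the para ester, so the reduction may stop at the aldehyde stage. Forcing it with more hydride or heat invites hydrodebromination, and the 4-hydroxybenzyl alcohol may ionize to a quinone methide during work-up and oligomerize. The fallback sets out from 10. Saponification (LiOH, THF/H2O, 50 °C, then acidification) should give 2,3,5-tribromo-4-hydroxybenzoic acid F3. BH3·THF (0 °C to rt, methanol quench) then reduces the carboxylic acid through its acyloxyborane to the benzylic alcohol 12. These conditions are not basic, do not attack aryl bromides and need no aluminium work-up.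

**Further compounds**

F1 | step 2 | methyl 2-bromo-6-methoxy-4-[(trimethylsilyl)oxy]cyclohexa-1,4-diene-1-carboxylate (racemic) | COC(=O)C1=C(Br)CC(O[Si](C)(C)C)=CC1OC
F2 | step 3 | methyl 2,5-dibromo-4-oxocyclohex-1-ene-1-carboxylate (racemic) | COC(=O)C1=C(Br)CC(=O)C(Br)C1
F3 | step 5 | 2,3,5-tribromo-4-hydroxybenzoic acid | OC(=O)c1cc(Br)c(O)c(Br)c1Br
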